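## Retrosynthetic overview

1. Ring E and the C20–O bond are made together in the last step: allylic alcohol 15 isomerises through an allyl cation (C18–C19 ring closure, hydroxyl return at C20), which also sets C18, C19, C20 and the (E)-C12=C13 alkene.
2. 15 comes from alkenyl triflate 14 (ring D with the C17 quaternary centre) and aldehyde 7 (rings A/B) by C12–C13 coupling.
3. 14 comes from 3-methylcyclohexenone (ring D, bought) by asymmetric conjugate addition of a homoallyl metal made from tiglic aldehyde.
4. 7 comes from (+)-sclareolide (rings A/B, bought): C3–O by enzymatic C–H hydroxylation, C8 by dehydration and hydrogenation.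
5. Ring order: A/B and D are purchased, E is formed last.

Atom numbering in names (triterpenoid style, always written with "C"): A/B decalin C1–C10 (C3 carbinol, C4 gem-dimethyl, C5/C10 ring fusion, C8 CH–CH3, C9 side-chain carbon), C11 (CH2), C12, C13 (alkene carbon in ring D), C14–C16 (CH2), C17 (angular methyl), C18 (ring-fusion CH), C19 (CH–CH3), C20 (C(CH3)OH), C21, C22. Plain numbers are compounds.

Assumption: the engineered P450BM3 variant that hydroxylates sclareolide at C3 is available as an expressed biocatalyst.
Assumption: in step 7 the ligand antipode that gives the (S) quaternary centre is used (about 90% ee expected); the minor diastereomer arising after coupling is removed by chromatography after step 10.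

## Route

Step 1
Reactants: 1 (+)-sclareolide
Product: 2 3β-hydroxysclareolide
Conditions: P450BM3 variant (E. coli lysate), NADP+, alcohol dehydrogenase/isopropanol, air, phosphate buffer pH 8, 25 °C
Reagents that add atoms: dioxygen, O=O
Why: Enzymatic C–H hydroxylation (oxygen rebound, retention) is established for sclareolide and gives the equatorial 3β-alcohol, so C3 (S) is set here.

Step 2
Reactants: 2 3β-hydroxysclareolide
Product: 3 N-methoxy-N-methylamide of 3β,8α-dihydroxy-8β-methyl-11-homodriman-12-oic acid
Conditions: MeNH(OMe)·HCl, AlMe3, CH2Cl2, 0 °C to rt; aqueous HCl work-up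
Reagents that add atoms: N,O-dimethylhydroxylamine hydrochloride, CNOC.Cl
Why: Weinreb aminolysis of the lactone by the aluminium amide made in the flask is irreversible, touches no stereocentre and frees the tertiary 8α-hydroxyl.

Step 3
Reactants: 3 dihydroxy Weinreb amide
Product: 5 3β-acetoxy-8(17)-ene Weinreb amide (exocyclic methylene on C8), via 3-O-acetyl hydroxy amide 4 (not isolated)
Conditions: Ac2O, pyridine, DMAP (cat.), CH2Cl2, 0 °C to rt; then SOCl2, −78 °C
Reagents that add atoms: acetic anhydride, CC(=O)OC(C)=O
Why: Selective acetylation of the secondary alcohol, then chlorosulfite dehydration (E2) of the equatorial tertiary alcohol, whose only anti-periplanar hydrogens are on the methyl group, gives mainly the exocyclic alkene; the minor ring C7 alkene converges in step 4.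

Step 4
Reactants: 5 3β-acetoxy-8(17)-ene Weinreb amide
Product: 6 3β-acetoxy-8β-methyl-8αH Weinreb amide
Conditions: H2 (1 atm), PtO2, EtOAc, rt
Reagents that add atoms: none
Why: Heterogeneous syn hydrogenation should occur from the α face, away from the axial C10 methyl and the β side chain on C9, which places H on C8 from below and sets the axial 8β-methyl (C8 S).

Step 5
Reactants: 6 3β-acetoxy-8β-methyl Weinreb amide
Product: 7 2-[(3S,5R,8S,9S,10R)-3-hydroxy-4,4,8,10-tetramethyl-trans-decalin-9-yl]acetaldehyde (3β-OH; 8β-CH3; 9β-CH2CHO)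
Conditions: LiAlH4, THF, −20 to 0 °C; aqueous potassium sodium tartrate work-up
Reagents that add atoms: none
Why: Hydride reduction of a Weinreb amide stops at the chelated hemiaminal and gives the aldehyde on work-up, while the same reagent cleaves the acetate.

Step 6
Reactants: 8 tiglic aldehyde ((E)-2-methylbut-2-enal)
Product: 9 (E)-3-methylpenta-1,3-diene
Conditions: Ph3PCH3Br, KOtBu, diglyme, 0 °C to rt; product distilled out
Reagents that add atoms: methyltriphenylphosphonium bromide, C[P+](c1ccccc1)(c1ccccc1)c1ccccc1.[Br-]
Why: Wittig methylenation is a 1,2-process on the enal and leaves the (E) trisubstituted alkene untouched.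

Step 7
Reactants: 9 (E)-3-methylpenta-1,3-diene; 10 3-methylcyclohex-2-en-1-one
Product: 12 trimethyl{[(3S)-3-methyl-3-[(E)-3-methylpent-3-en-1-yl]cyclohex-1-en-1-yl]oxy}silane, via homoallyl zirconocene chloride 11 (not isolated)
Conditions: Cp2Zr(H)Cl, CH2Cl2, rt; then 10, CuCl (10 mol%), AgNTf2 (11 mol%), chiral binaphthol-derived phosphoramidite (10 mol%), Me3SiCl, Et2O, 0 °C to rt; non-aqueous work-up
Reagents that add atoms: chlorotrimethylsilane, C[Si](C)(C)Cl
Why: Hydrozirconation adds 1,2 to the terminal vinyl group of the diene, and the copper-catalysed asymmetric conjugate addition with silyl trapping builds the C17 quaternary centre as (S) under ligand control and fixes the enol ether toward C18.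

Step 8
Reactants: 12 silyl enol ether
Product: 14 (3S)-3-methyl-3-[(E)-3-methylpent-3-en-1-yl]cyclohex-1-en-1-yl trifluoromethanesulfonate, via lithium enolate 13 (not isolated)
Conditions: MeLi, THF, −78 to 0 °C; then PhNTf2, −78 °C to rt; aqueous NH4Cl work-up
Reagents that add atoms: N-phenylbis(trifluoromethanesulfonimide), O=S(=O)(N(c1ccccc1)S(=O)(=O)C(F)(F)F)C(F)(F)F
Why: MeLi cleaves the silyl enol ether to the regiodefined lithium enolate, which is O-triflated before it can equilibrate (enolate triflation).

Step 9
Reactants: 14 alkenyl triflate; 7 aldehyde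
Product: 15 allylic alcohol (C12 carbinol, both epimers; C13=C18 alkene in ring D; 3β-OH free)
Conditions: CrCl2, NiCl2 (2 mol%), DMF, rt
Reagents that add atoms: none
Why: Nozaki–Hiyama–Kishi coupling: the alkenylchromium formed via nickel adds chemoselectively to the aldehyde in the presence of the free alcohol; the new C12 centre is formed as a mixture, which does not matter because it is erased in step 10.

Step 10
Reactants: 15 allylic alcohol
Product: 17 CNP0338143.1, via transposed allylic alcohol 16 (not isolated)
Conditions: Re2O7 (5 mol%), H2O (3 equiv), CH2Cl2/(CF3)2CHOH 4:1, −20 to 0 °C; Et3N quench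
Reagents that add atoms: water, O
Why: Proposed new method: Re2O7 esterifies the allylic alcohol and the perrhenate undergoes the known chair-like [3,3] 1,3-transposition (C11 pseudo-equatorial) to the (E)-C12=C13 isomer 16, which ionises to an (E) allyl cation; the tethered (E)-trisubstituted alkene attacks C18 through the only chair transition state its tether allows (cis fusion with H18 cis to the C17 methyl, C19 methyl equatorial) and the tertiary C20 cation is captured anti to the new C18–C19 bond by perrhenate or water in the ion pair, so that after Re–O hydrolysis the equatorial 20-OH with axial methyl results and C18 (R), C19 (R), C20 (R) and the alkene geometry are set in one isomerisation; the closest known chemistry is Re2O7-catalysed allylic alcohol transposition with trapping of the cation by tethered nucleophiles and the acid-promoted allyl-cation polyene cyclisation ended by water or formate, but a carbocyclisation in which the hydroxyl lost at C12 is returned stereospecifically to the terminating carbon has not been described.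

## Compound list

1 | (+)-sclareolide, (3aR,5aS,9aS,9bR)-3a,6,6,9a-tetramethyldecahydronaphtho[2,1-b]furan-2(1H)-one | O=C1C[C@H]2[C@](C)(O1)CC[C@H]3C(C)(C)CCC[C@]23C | starting material
2 | 3β-hydroxysclareolide (equatorial 3S alcohol on ring A) | O=C1C[C@H]2[C@](C)(O1)CC[C@H]3C(C)(C)[C@@H](O)CC[C@]23C | intermediate
3 | N-methoxy-N-methylamide of 3β,8α-dihydroxy-8β-methyl-11-homodriman-12-oic acid | CON(C)C(=O)C[C@H]1[C@](C)(O)CC[C@H]2C(C)(C)[C@@H](O)CC[C@]12C | intermediate
4 | 3-O-acetate of 3 (8α-OH free) | CON(C)C(=O)C[C@H]1[C@](C)(O)CC[C@H]2C(C)(C)[C@@H](OC(C)=O)CC[C@]12C | intermediate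
5 | 3β-acetoxy-8(17)-ene Weinreb amide (exocyclic C8 methylene, 5α-H, 9α-H, 10β-CH3) | CON(C)C(=O)C[C@H]1C(=C)CC[C@H]2C(C)(C)[C@@H](OC(C)=O)CC[C@]12C | intermediate
6 | 3β-acetoxy-8β-methyl-8αH Weinreb amide (C8 methyl axial, cis to C10 methyl and C9 side chain) | CON(C)C(=O)C[C@H]1[C@@H](C)CC[C@H]2C(C)(C)[C@@H](OC(C)=O)CC[C@]12C | intermediate
7 | 2-[(3S,5R,8S,9S,10R)-3-hydroxy-4,4,8,10-tetramethyl-trans-decalin-9-yl]acetaldehyde | O=CC[C@H]1[C@@H](C)CC[C@H]2C(C)(C)[C@@H](O)CC[C@]12C | intermediate
8 | tiglic aldehyde, (E)-2-methylbut-2-enal | C/C=C(\C)C=O | starting material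
9 | (E)-3-methylpenta-1,3-diene | C/C=C(\C)C=C | intermediate
10 | 3-methylcyclohex-2-en-1-one | CC1=CC(=O)CCC1 | starting material
11 | chlorobis(cyclopentadienyl)[(E)-3-methylpent-3-en-1-yl]zirconium | C/C=C(\C)CC[Zr](Cl)(C1C=CC=C1)C1C=CC=C1 | intermediate
12 | trimethyl{[(3S)-3-methyl-3-[(E)-3-methylpent-3-en-1-yl]cyclohex-1-en-1-yl]oxy}silane | C[Si](C)(C)OC1=C[C@](C)(CC/C(C)=C/C)CCC1 | intermediate
13 | lithium (3S)-3-methyl-3-[(E)-3-methylpent-3-en-1-yl]cyclohex-1-en-1-olate | [Li]OC1=C[C@](C)(CC/C(C)=C/C)CCC1 | intermediate
14 | (3S)-3-methyl-3-[(E)-3-methylpent-3-en-1-yl]cyclohex-1-en-1-yl trifluoromethanesulfonate | O=S(=O)(OC1=C[C@](C)(CC/C(C)=C/C)CCC1)C(F)(F)F | intermediate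
15 | allylic alcohol: C12 carbinol (both epimers) joining C11 of the A/B decalin of 7 to C13 of the (17S)-cyclohexene (C13=C18), 3β-OH free | C/C=C(\C)CC[C@]1(C)CCCC(=C1)C(O)C[C@H]2[C@@H](C)CC[C@H]3C(C)(C)[C@@H](O)CC[C@]23C | intermediate
16 | transposed allylic alcohol: C18 carbinol (both epimers), (E)-C12=C13 exocyclic alkene | C/C=C(\C)CC[C@]1(C)CCC/C(=C\C[C@H]2[C@@H](C)CC[C@H]3C(C)(C)[C@@H](O)CC[C@]23C)C1O | intermediate
17 | CNP0338143.1, (3S,5R,8S,9S,10R,12E,17S,18R,19R,20R): 3β-hydroxy trans-A/B decalin (8β-CH3) linked by C11H2–C12H=C13 to the cis-D/E decalin with 17β-CH3, 18β-H, 19β-CH3, 20β-CH3, 20α-OH | C[C@@H]1[C@H]2/C(=C/C[C@H]3[C@@H](C)CC[C@H]4C(C)(C)[C@@H](O)CC[C@]34C)CCC[C@@]2(C)CC[C@@]1(C)O | target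

## Step count and risks

Total steps: 10. Longest linear sequence: 7 (steps 1–5, 9, 10); the other branch is steps 6–8.

Most likely to fail:

Step 10 (the proposed new step). The C20 cation may eliminate to alkenes, or the hydroxyl may return without facial control. Fallback with known chemistry: run the ring closure as a classical solvolytic allyl-cation polyene cyclisation. Allylic alcohol 15 is stirred in anhydrous formic acid/pentane at room temperature, which ionises the allylic alcohol, closes ring E and traps the tertiary cation as its formate (the 3-hydroxyl is formylated too), giving the 3,20-bis-formate F1. K2CO3 in methanol then cleaves both formates and the route is rejoined at 17.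

Step 7. The copper-catalysed addition of the diene-derived alkylzirconium may be low-yielding or poorly enantioselective. Fallback: the alkylzirconium 11 is quenched with N-bromosuccinimide to give (E)-5-bromo-3-methylpent-2-ene F2, which is converted with magnesium in Et2O into (E)-(3-methylpent-3-en-1-yl)magnesium bromide F3. F3 is added to enone 10 under Cu(OTf)2/chiral N-heterocyclic carbene catalysis with Me3SiCl present, and the route is rejoined at silyl enol ether 12.

Step 4. Hydrogenation may give the wrong C8 epimer or move the alkene into the unreactive tetrasubstituted position. Fallback: set C8 by ionic hydrogenation at the lactone stage. 3β-Hydroxysclareolide 2 is treated with Et3SiH in CF3CO2H/CH2Cl2; the tertiary lactone ionises at C8 as a tert-butyl ester does and the cation is reduced from the open α face, giving after basic work-up 3β-hydroxy-8β-methyl-8αH-11-homodriman-12-oic acid F4. Coupling with MeNH(OMe)·HCl and a carbodiimide gives the N-methoxy-N-methylamide F5, and LiAlH4 reduction rejoins the route at aldehyde 7.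

## Further compounds

F1 | step 10 | 3,20-bis-formate of 17 | C[C@@H]1[C@H]2/C(=C/C[C@H]3[C@@H](C)CC[C@H]4C(C)(C)[C@@H](OC=O)CC[C@]34C)CCC[C@@]2(C)CC[C@@]1(C)OC=O
F2 | step 7 | (E)-5-bromo-3-methylpent-2-ene | C/C=C(\C)CCBr
F3 | step 7 | (E)-(3-methylpent-3-en-1-yl)magnesium bromide | C/C=C(\C)CC[Mg]Br
F4 | step 4 | 3β-hydroxy-8β-methyl-8αH-11-homodriman-12-oic acid | OC(=O)C[C@H]1[C@@H](C)CC[C@H]2C(C)(C)[C@@H](O)CC[C@]12C
F5 | step 4 | N-methoxy-N-methylamide of F4 | CON(C)C(=O)C[C@H]1[C@@H](C)CC[C@H]2C(C)(C)[C@@H](O)CC[C@]12C
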